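The route rests on cutting the C8–C9 bond of ring B (C5–C10). Ring A is locally mirror-symmetric: C4 and C10 each carry an axial methyl and an equatorial carbon on either side of C5. Excising the arene of cheap (+)-dehydroabietic acid therefore delivers ring A of the antipodal labdane series, once its carboxyl carbon is read as C9 and its aryl-bound carbon as C18. The key step, a SmI2 ketyl–olefin cyclisation, exploits the vicinal C8 carbinol/C9 methine pair. It closes ring B, sets both centres and saturates C11 in one operation. Its precursor is a monocyclic methyl ketone whose E-alkene already carries the complete C11–C16 side chain.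

Key step: step 11

Remark: from compound 4 on, atoms carry the labdane numbers of the target; abietane C18 becomes C9, abietane C9 becomes C18, abietane C4/C10, C19/C20 and C1/C3 change places, C2 and C5–C8 keep their numbers; compounds 1, 9, 18 and 22 are taken as catalogue items.

Step 1
Reactants: 1 (+)-dehydroabietic acid
Product: 2 dehydroabietinol
Conditions: LiAlH4, THF, 0 °C to reflux
Reagents that add atoms: none
Why: Hydride reduction of the carboxylic acid with LiAlH4 gives the neopentyl primary alcohol, and no stereocentre is touched.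

Step 2
Reactants: 2 dehydroabietinol
Product: 3 dehydroabietinyl acetate
Conditions: Ac2O, pyridine, DMAP (cat.), CH2Cl2, rt
Reagents that add atoms: acetic anhydride CC(=O)OC(C)=O
Why: DMAP-catalysed acetylation masks the future C9 oxygen as an ester that withstands RuO4, which keeps the two equatorial carbons on ring A different from each other.

Step 3
Reactants: 3 dehydroabietinyl acetate
Product: 4 seco diacid
Conditions: RuCl3·xH2O (5 mol %), NaIO4 (excess), CCl4/MeCN/H2O, rt
Reagents that add atoms: sodium periodate [Na+].[O-]I(=O)(=O)=O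
Why: RuO4 made in situ degrades the trialkylbenzene ring (arene-to-carboxylic-acid oxidation), so only the two ring carbons bonded to sp3 carbons survive as CO2H groups, while the three ring A stereocentres offer no oxidisable handle and are kept.

Step 4
Reactants: 4 seco diacid
Product: 6 hydroxy diester, via acetoxy diester 5 (not isolated)
Conditions: MeI, K2CO3, DMF, rt; then MeOH, rt
Reagents that add atoms: iodomethane CI
Why: Carboxylate O-alkylation (SN2 on MeI) is insensitive to the hindrance of the tertiary acid, and base-catalysed transesterification with methanol then removes only the acetate because exchange at the methyl esters is degenerate.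

Step 5
Reactants: 6 hydroxy diester
Product: 7 aldehyde diester
Conditions: Dess–Martin periodinane, CH2Cl2, rt
Reagents that add atoms: none
Why: Dess–Martin oxidation takes the neopentyl alcohol to the aldehyde, which has no alpha hydrogen and cannot epimerise.

Step 6
Reactants: 7 aldehyde diester
Product: 8 E-iodoalkene diester
Conditions: CrCl2, CHI3, THF, 0 °C to rt
Reagents that add atoms: iodoform IC(I)I
Why: Takai olefination through the geminal dichromium reagent is selective for aldehydes over esters and gives the E-iodoalkene, a preference reinforced by the quaternary neighbour C10.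

Step 7
Reactants: 9 (R)-2-methylbutane-1,4-diol
Product: 10 monosilyl ether
Conditions: TBSCl (1 equiv), imidazole, CH2Cl2, −20 °C
Reagents that add atoms: tert-butyldimethylsilyl chloride CC(C)(C)[Si](C)(C)Cl
Why: Kinetically controlled silylation picks the unbranched hydroxyl (future C15) over the beta-branched one, and the stereocentre (future C13) comes from the chiral pool and is not touched.

Step 8
Reactants: 10 monosilyl ether
Product: 11 side-chain iodide
Conditions: I2, PPh3, imidazole, CH2Cl2, 0 °C
Reagents that add atoms: iodine II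
Why: Appel-type iodination replaces the remaining primary hydroxyl by SN2 at a carbon that is not stereogenic.

Step 9
Reactants: 11 side-chain iodide; 8 E-iodoalkene diester
Product: 13 E-alkene diester, via alkylzinc iodide 12 (not isolated)
Conditions: Zn dust, LiCl, THF, 40 °C; then 8, Pd(dppf)Cl2 (5 mol %), THF, rt
Reagents that add atoms: none
Why: Negishi coupling, in which zinc insertion gives a primary alkylzinc iodide that tolerates esters and zerovalent palladium formed from Pd(dppf)Cl2 joins it to the iodoalkene (C11–C12 bond) with retention of the E geometry.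

Step 10
Reactants: 13 E-alkene diester
Product: 15 seco keto ester, via Weinreb amide 14 (not isolated)
Conditions: MeNH(OMe)·HCl, i-PrMgCl, THF, −20 °C; then MeMgBr, 0 °C
Reagents that add atoms: methylmagnesium bromide C[Mg]Br
Why: Weinreb ketone synthesis in one flask, in which the magnesium amide attacks only the unhindered C8 ester (the tertiary C18 ester is shielded) and the chelated adduct of MeMgBr stops at the methyl ketone.

Step 11
Reactants: 15 seco keto ester
Product: 16 bicyclic hydroxy ester
Conditions: SmI2 (4 equiv), HMPA, t-BuOH (2 equiv), THF, 0 °C to rt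
Reagents that add atoms: none
Why: SmI2–HMPA transfers one electron to the C8 ketone, the samarium-bound ketyl radical adds to C9 of the alkene, and the C11 radical is reduced by a second SmI2 and protonated by t-BuOH, which leaves the saturated C11 methylene. The closest known reaction type is the samarium diiodide ketyl–olefin reductive cyclisation of unactivated olefinic ketones. Ring B closes in the 6-exo-trig mode through a chair-like transition state spanned by the trans-diequatorial arms on C5 and C10, so the trans ring fusion is inherited from ring A. C9 is controlled by the E-alkene lying pseudo-equatorial, which puts H-9 axial and anti to the C10 methyl, because a pseudo-axial C11 chain would clash with H-5 and H-7. C8 is controlled by the bulky HMPA-solvated oxygen–samarium group, which takes the pseudo-equatorial site trans to the alkene and away from the axial C10 methyl and so leaves the C8 methyl axial and the hydroxyl equatorial. The step needs exo rather than 7-endo attack and cyclisation before ketyl protonation: the alkyl group on C11 retards endo attack, the quaternary C10 and the rigid ring A hold the reacting ends close, and the weak acid t-BuOH keeps ketyl formation reversible.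

Step 12
Reactants: 16 bicyclic hydroxy ester
Product: 17 8,18-diol
Conditions: LiAlH4, THF, 0 °C to rt
Reagents that add atoms: none
Why: LiAlH4 reduces the equatorial C18 ester to the primary alcohol while the silyl ether and the tertiary alkoxide stay inert.

Step 13
Reactants: 17 8,18-diol; 18 angelic acid
Product: 20 18-angelate silyl ether, via mixed anhydride 19 (not isolated)
Conditions: 18, 2,4,6-trichlorobenzoyl chloride, Et3N, toluene, rt; then 17, 80 °C
Reagents that add atoms: none
Why: Acylation through the Yamaguchi-type mixed anhydride without a nucleophilic catalyst avoids the addition–elimination path that turns angelate into tiglate, and only the primary C18 hydroxyl reacts because the C8 hydroxyl is tertiary.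

Step 14
Reactants: 20 18-angelate silyl ether
Product: 21 18-angelate 8,15-diol
Conditions: AcOH/THF/H2O (3:1:1), rt
Reagents that add atoms: none
Why: Mild acid hydrolysis cleaves the primary silyl ether and leaves the tertiary alcohol and the Z-enoate untouched.

Step 15
Reactants: 21 18-angelate 8,15-diol; 22 Meldrum's acid
Product: 23 target CNP0286290.1
Conditions: 22 (1.1 equiv), toluene, 80 °C
Reagents that add atoms: none
Why: Alcoholysis of Meldrum's acid opens the dioxanedione at one carbonyl and loses acetone to give the malonic half ester directly, and the primary C15 hydroxyl outcompetes the tertiary C8 hydroxyl.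

Compound list

1 | (+)-dehydroabietic acid, abieta-8,11,13-trien-18-oic acid, (4R,5R,10S) in abietane numbering | CC(C)c1ccc2c(c1)CC[C@@H]3[C@]2(C)CCC[C@@]3(C)C(=O)O | starting material
2 | dehydroabietinol, abieta-8,11,13-trien-18-ol, (4R,5R,10S) | CC(C)c1ccc2c(c1)CC[C@@H]3[C@]2(C)CCC[C@@]3(C)CO | intermediate
3 | dehydroabietinyl acetate, 18-acetoxyabieta-8,11,13-triene, (4R,5R,10S) | CC(C)c1ccc2c(c1)CC[C@@H]3[C@]2(C)CCC[C@@]3(C)COC(C)=O | intermediate
4 | (1S,2S,3R)-3-(acetoxymethyl)-2-(2-carboxyethyl)-1,3-dimethylcyclohexane-1-carboxylic acid (both methyls and the C2 chain on one face) | OC(=O)[C@@]1(C)CCC[C@](COC(C)=O)(C)[C@@H]1CCC(=O)O | intermediate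
5 | dimethyl ester of 4, methyl (1S,2S,3R)-3-(acetoxymethyl)-2-(3-methoxy-3-oxopropyl)-1,3-dimethylcyclohexane-1-carboxylate | COC(=O)[C@@]1(C)CCC[C@](COC(C)=O)(C)[C@@H]1CCC(=O)OC | intermediate
6 | methyl (1S,2S,3R)-3-(hydroxymethyl)-2-(3-methoxy-3-oxopropyl)-1,3-dimethylcyclohexane-1-carboxylate | COC(=O)[C@@]1(C)CCC[C@](CO)(C)[C@@H]1CCC(=O)OC | intermediate
7 | methyl (1S,2S,3R)-3-formyl-2-(3-methoxy-3-oxopropyl)-1,3-dimethylcyclohexane-1-carboxylate | COC(=O)[C@@]1(C)CCC[C@](C=O)(C)[C@@H]1CCC(=O)OC | intermediate
8 | methyl (1S,2S,3R)-3-[(E)-2-iodoethenyl]-2-(3-methoxy-3-oxopropyl)-1,3-dimethylcyclohexane-1-carboxylate | COC(=O)[C@@]1(C)CCC[C@](/C=C/I)(C)[C@@H]1CCC(=O)OC | intermediate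
9 | (R)-2-methylbutane-1,4-diol | OC[C@H](C)CCO | starting material
10 | (R)-4-(tert-butyldimethylsilyloxy)-2-methylbutan-1-ol | OC[C@H](C)CCO[Si](C)(C)C(C)(C)C | intermediate
11 | (R)-tert-butyl(4-iodo-3-methylbutoxy)dimethylsilane | IC[C@H](C)CCO[Si](C)(C)C(C)(C)C | intermediate
12 | [(R)-4-(tert-butyldimethylsilyloxy)-2-methylbutyl]zinc iodide | I[Zn]C[C@H](C)CCO[Si](C)(C)C(C)(C)C | intermediate
13 | methyl (1S,2S,3S)-3-[(1E,4S)-6-(tert-butyldimethylsilyloxy)-4-methylhex-1-en-1-yl]-2-(3-methoxy-3-oxopropyl)-1,3-dimethylcyclohexane-1-carboxylate | COC(=O)[C@@]1(C)CCC[C@](/C=C/C[C@H](C)CCO[Si](C)(C)C(C)(C)C)(C)[C@@H]1CCC(=O)OC | intermediate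
14 | C8 N-methoxy-N-methylamide of 13 | COC(=O)[C@@]1(C)CCC[C@](/C=C/C[C@H](C)CCO[Si](C)(C)C(C)(C)C)(C)[C@@H]1CCC(=O)N(C)OC | intermediate
15 | methyl (1S,2S,3S)-3-[(1E,4S)-6-(tert-butyldimethylsilyloxy)-4-methylhex-1-en-1-yl]-1,3-dimethyl-2-(3-oxobutyl)cyclohexane-1-carboxylate (8-oxo-8,9-secolabd-9(11)E-ene) | COC(=O)[C@@]1(C)CCC[C@](/C=C/C[C@H](C)CCO[Si](C)(C)C(C)(C)C)(C)[C@@H]1CCC(C)=O | intermediate
16 | methyl (4S,5S,8S,9S,10R,13S)-15-(tert-butyldimethylsilyloxy)-8-hydroxylabdan-18-oate (trans-decalin, 8-OH and C9 chain equatorial, C17 and C20 axial) | COC(=O)[C@@]1(C)CCC[C@]2(C)[C@@H]1CC[C@](C)(O)[C@H]2CC[C@H](C)CCO[Si](C)(C)C(C)(C)C | intermediate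
17 | (4S,5S,8S,9S,10R,13S)-15-(tert-butyldimethylsilyloxy)labdane-8,18-diol | OC[C@@]1(C)CCC[C@]2(C)[C@@H]1CC[C@](C)(O)[C@H]2CC[C@H](C)CCO[Si](C)(C)C(C)(C)C | intermediate
18 | angelic acid, (Z)-2-methylbut-2-enoic acid | C/C=C(/C)C(=O)O | starting material
19 | angelic 2,4,6-trichlorobenzoic anhydride (Z) | C/C=C(/C)C(=O)OC(=O)c1c(Cl)cc(Cl)cc1Cl | intermediate
20 | (4S,5S,8S,9S,10R,13S)-15-(tert-butyldimethylsilyloxy)-8-hydroxylabdan-18-yl angelate | C/C=C(/C)C(=O)OC[C@@]1(C)CCC[C@]2(C)[C@@H]1CC[C@](C)(O)[C@H]2CC[C@H](C)CCO[Si](C)(C)C(C)(C)C | intermediate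
21 | (4S,5S,8S,9S,10R,13S)-8,15-dihydroxylabdan-18-yl angelate | C/C=C(/C)C(=O)OC[C@@]1(C)CCC[C@]2(C)[C@@H]1CC[C@](C)(O)[C@H]2CC[C@H](C)CCO | intermediate
22 | Meldrum's acid, 2,2-dimethyl-1,3-dioxane-4,6-dione | CC1(C)OC(=O)CC(=O)O1 | starting material
23 | CNP0286290.1, (4S,5S,8S,9S,10R,13S)-18-angeloyloxy-8-hydroxylabdan-15-yl hydrogen malonate | C/C=C(/C)C(=O)OC[C@@]1(C)CCC[C@]2(C)[C@@H]1CC[C@](C)(O)[C@H]2CC[C@H](C)CCOC(=O)CC(=O)O | target

Total step count: 15. Longest linear sequence: 13 (steps 1–6 and 9–15, from 1).

Steps most likely to fail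

Step 11. The ketyl may be protonated and reduced to the C8 secondary alcohol before it reaches the unactivated alkene, whose attacked carbon sits next to a quaternary centre. The fallback activates the acceptor and brings the side chain in afterwards. It sets out from aldehyde 7 and comes back at 16.
- A Horner–Wadsworth–Emmons reaction of 7 with diethyl (phenylsulfonyl)methylphosphonate (NaH, THF) should give the E-vinyl sulfone diester F4.
- The one-flask Weinreb sequence of step 10 converts F4 into the keto vinyl sulfone F5.
- SmI2 in THF/MeOH closes ring B on the electron-poor alkene to give the C11 phenyl sulfone F6.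
- The dianion of F6 (n-BuLi, THF/DMPU, −78 °C) is alkylated with iodide 11 to give the chain-extended sulfone F7, a mixture at C11.
- Mg in MeOH removes the sulfonyl group to give 16.

Step 3. Benzylic oxidation next to the arene may outrun ring cleavage. This would deactivate the ring and lead to loss of one chain carbon by over-oxidation. The fallback raises the electron density of the arene first. It sets out from 3 and comes back at 4.
- Friedel–Crafts acetylation (AcCl, AlCl3, CH2Cl2) gives 12-acetyldehydroabietinyl acetate F1.
- Baeyer–Villiger oxidation (mCPBA, CH2Cl2) gives 12-acetoxydehydroabietinyl acetate F2.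
- Selective cleavage of the aryl acetate (NH4OAc, aqueous MeOH) gives 12-hydroxydehydroabietinyl acetate F3.
- The phenol ring of F3 is degraded much faster by RuCl3/NaIO4 to give 4.

Step 13. Acylation of the neopentyl hydroxyl may be so slow that Z to E isomerisation of the acyl donor sets in at the temperature needed. The fallback builds the Z-alkene on the ester instead of transferring it. It sets out from 17 and comes back at 20.
- Coupling of 17 with 2-[bis(2,2,2-trifluoroethoxy)phosphoryl]propanoic acid (DCC, DMAP, CH2Cl2) gives the 18-phosphonopropionate F8.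
- Still–Gennari olefination with acetaldehyde (KHMDS, 18-crown-6, THF, −78 °C) gives the Z-configured angelate 20.

Further compounds

F1 | step 3 | 12-acetyldehydroabietinyl acetate | CC(C)c1c(C(C)=O)cc2c(c1)CC[C@@H]3[C@]2(C)CCC[C@@]3(C)COC(C)=O
F2 | step 3 | 12-acetoxydehydroabietinyl acetate | CC(C)c1c(OC(C)=O)cc2c(c1)CC[C@@H]3[C@]2(C)CCC[C@@]3(C)COC(C)=O
F3 | step 3 | 12-hydroxydehydroabietinyl acetate | CC(C)c1c(O)cc2c(c1)CC[C@@H]3[C@]2(C)CCC[C@@]3(C)COC(C)=O
F4 | step 11 | E-vinyl sulfone diester | COC(=O)[C@@]1(C)CCC[C@](/C=C/S(=O)(=O)c2ccccc2)(C)[C@@H]1CCC(=O)OC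
F5 | step 11 | keto vinyl sulfone | COC(=O)[C@@]1(C)CCC[C@](/C=C/S(=O)(=O)c2ccccc2)(C)[C@@H]1CCC(C)=O
F6 | step 11 | C11 phenyl sulfone (bicyclic, 8-hydroxy, C18 methyl ester) | COC(=O)[C@@]1(C)CCC[C@]2(C)[C@@H]1CC[C@](C)(O)[C@H]2CS(=O)(=O)c3ccccc3
F7 | step 11 | chain-extended sulfone (mixture at C11) | COC(=O)[C@@]1(C)CCC[C@]2(C)[C@@H]1CC[C@](C)(O)[C@H]2C(C[C@H](C)CCO[Si](C)(C)C(C)(C)C)S(=O)(=O)c3ccccc3
F8 | step 13 | 18-phosphonopropionate (mixture at the phosphonate carbon) | CC(C(=O)OC[C@@]1(C)CCC[C@]2(C)[C@@H]1CC[C@](C)(O)[C@H]2CC[C@H](C)CCO[Si](C)(C)C(C)(C)C)P(=O)(OCC(F)(F)F)OCC(F)(F)F
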